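**Plan**
Retrosynthesis: cut the C6–O ester bond and the C8–C9 epoxide, then C7–O (ene transposition of a C7=C8 alkene), then the C3–C4 bond of the cyclopentane (samarium Barbier), then C3–O/C4–O/C5–H (cyclic hydroboration of a C1-vinyl/C5-alkylidene diene), C4=C5 (aldol condensation) and C1–vinyl (conjugate addition to 3,6-dimethylcyclohepta-2,6-dienone).
Forward: the seven-membered ring is made first, by one-carbon ring expansion of 3,6-dimethylcyclohexenone; the five-membered ring closes second, in step 12, onto the finished cycloheptene.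
Enabling feature: the carbinol carbon C4 lies in the cyclopentane C1–C2–C3–C4–C5 and is bonded to the fusion carbon C5, so a C5 isobutyryl ketone clamped to O6 by samarium can be attacked by C3 of a C1 iodoethyl arm.
Stereochemistry: C1 from the catalyst of the conjugate addition; C6 from a CBS reduction; C5 (trans ring fusion) from intramolecular hydride delivery out of the C1 arm; C4 from the O4–Sm–O6 chelate; C7 from singlet oxygen attacking anti to O6; C8/C9 from O6-directed epoxidation.

Key step: step 12

Remark on numbering: atoms are numbered as in the target (C1 quaternary C–CH3; C2, C3 the ring CH2 groups; C4 the isopropyl carbinol; C5 fusion CH; C6 ester carbon; C7 carbinol; C8(CH3)/C9 epoxide; C10 CH2), and monocyclic intermediates keep these numbers. β is the face carrying the C1 methyl, α the opposite face.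
Assumption: the exocyclic C4=C5 alkene of 12–14 is drawn Z (isopropyl turned away from the quaternary C1); either geometry would serve, because C4 ends as a ketone.
Compounds 2, 4 and 5 are racemic; chirality first enters in step 5.

Step 1
Reactants: 1 3-methylcyclohex-2-en-1-one
Product: 2 3,6-dimethylcyclohex-2-en-1-one (racemic)
Conditions: LDA, THF, −78 °C; MeI, −78 → 0 °C
Reagents that add atoms: iodomethane, CI
Why: Kinetic α′-enolate alkylation of a cyclohexenone places the methyl group on C6 of the enone; this centre is racemic and is later flattened to sp2 (it becomes C8).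

Step 2
Reactants: 2 3,6-dimethylcyclohex-2-en-1-one
Product: 3 1,4-dimethyl-2-(trimethylsilyloxy)cyclohexa-1,3-diene
Conditions: LDA, THF, −78 °C; TMSCl
Reagents that add atoms: chlorotrimethylsilane, C[Si](C)(C)Cl
Why: Silyl enol ether formation: a second kinetic deprotonation at the only α′ hydrogen and O-silylation should give the cross-conjugated 2-silyloxydiene.

Step 3
Reactants: 3 1,4-dimethyl-2-(trimethylsilyloxy)cyclohexa-1,3-diene
Product: 4 3,6-dimethyl-1-(trimethylsilyloxy)bicyclo[4.1.0]hept-2-ene (racemic)
Conditions: Et2Zn, CH2I2, CH2Cl2, 0 °C → rt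
Reagents that add atoms: diiodomethane, ICI
Why: Furukawa-modified Simmons–Smith cyclopropanation is fastest at the electron-rich silyl enol ether double bond of a 2-silyloxydiene and adds the carbon that becomes C7.

Step 4
Reactants: 4 3,6-dimethyl-1-(trimethylsilyloxy)bicyclo[4.1.0]hept-2-ene
Product: 6 3,6-dimethylcyclohepta-2,6-dien-1-one, via chloro enone 5 (not isolated)
Conditions: FeCl3, DMF, 0 °C → rt; NaOAc, MeOH, reflux
Reagents that add atoms: none
Why: Saegusa–Ito ring expansion: FeCl3 oxidises the silyloxycyclopropane, β-scission of the internal bond gives the tertiary β-keto radical, which takes up chlorine, and acetate-mediated loss of HCl should give the symmetrical cross-conjugated dienone.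

Step 5
Reactants: 6 3,6-dimethylcyclohepta-2,6-dien-1-one; 7 vinylmagnesium bromide
Product: 8 (R)-3,6-dimethyl-6-vinylcyclohept-2-en-1-one
Conditions: 7, Me2AlCl, Et2O, 0 °C; then 6, CuTC (cat.), chiral phosphoramidite ligand (cat.), Et2O, −30 °C; aq. HCl
Reagents that add atoms: none
Why: Copper-catalysed asymmetric conjugate addition of an alkenylalane to a β-methyl cyclic enone builds the quaternary C1; the two enone halves of 6 are equivalent, so only the π-face is selected, and the ligand antipode is taken that gives (R)-C1 (methyl β, vinyl α).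

Step 6
Reactants: 8 (R)-3,6-dimethyl-6-vinylcyclohept-2-en-1-one; 9 isobutyraldehyde
Product: 12 (Z)-3,6-dimethyl-7-(2-methylpropylidene)-6-vinylcyclohept-2-en-1-one (quaternary centre as in 8), via aldol adduct 10 (not isolated), via aldol mesylate 11 (not isolated)
Conditions: LDA, THF, −78 °C; 9; MsCl, −78 → 0 °C; DBU, rt
Reagents that add atoms: none
Why: Aldol condensation: the kinetic lithium enolate forms at C5 (the only α′ position), adds to the aldehyde, and mesylation with E1cB elimination gives the α-alkylidene ketone, so the stereocentres of 10 and 11 disappear.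

Step 7
Reactants: 12 the C5-isobutylidene dienone
Product: 13 the 6α (S) alcohol of 12
Conditions: (R)-Me-CBS (cat.), catecholborane, toluene, −78 °C
Reagents that add atoms: none
Why: Corey–Bakshi–Shibata reduction, 1,2-selective and under catalyst control: the fully substituted C5 alkylidene flank acts as the large group, so the (R)-catalyst should deliver hydride to the β face of C6 and give the 6α alcohol regardless of the remote C1 centre.

Step 8
Reactants: 13 the 6α alcohol
Product: 14 the 6α methoxymethyl ether of 13
Conditions: MOMCl, i-Pr2NEt, CH2Cl2, 0 °C → rt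
Reagents that add atoms: chloromethyl methyl ether, COCCl
Why: MOM ether formation under amine base; the group should withstand borane, peroxide, iodination and SmI2 and later provides the chelating oxygen.

Step 9
Reactants: 14 the MOM-protected triene
Product: 16 the C3,C4-diol (1α-CH2CH2OH; 5β-CH(OH)iPr; 5α-H), via thexylborinane 15 (not isolated)
Conditions: ThxBH2 (from BH3·THF and 2,3-dimethylbut-2-ene), THF, 0 °C → rt, dilute; NaOH, H2O2, 0 °C → rt
Reagents that add atoms: hydrogen peroxide, OO
Why: Cyclic hydroboration of a 1,5-diene: thexylborane adds first to the vinyl group (boron on C3), and the remaining B–H then adds to C4=C5 through a chair-like six-membered transition state with boron on C4 and hydrogen delivered to C5 from the α face where the arm sits, so C5–H becomes α (trans to the C1 methyl) before oxidation with retention gives the diol.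

Step 10
Reactants: 16 the C3,C4-diol
Product: 17 the C3 iodide with free C4–OH
Conditions: I2, PPh3, imidazole, CH2Cl2, 0 °C
Reagents that add atoms: iodine, II
Why: Garegg–Samuelsson iodination converts the unhindered primary C3–OH by SN2 and should leave the secondary C4–OH, flanked by isopropyl and the ring, untouched.

Step 11
Reactants: 17 the iodo alcohol
Product: 18 the iodo ketone (1α-(2-iodoethyl); 5β-isobutyryl; 6α-OMOM; cyclohept-7-ene)
Conditions: Dess–Martin periodinane, NaHCO3, CH2Cl2, 0 °C → rt
Reagents that add atoms: none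
Why: Dess–Martin oxidation under buffered, non-basic conditions gives the isopropyl ketone without epimerising C5 or eliminating the β-MOM ether; the provisional C4 centre is erased.

Step 12
Reactants: 18 the iodo ketone
Product: 19 the trans-fused hydroazulenol (4β-OH; 4α-iPr; 5α-H; 6α-OMOM; C7=C8)
Conditions: SmI2, HMPA, THF, −78 → 0 °C; aq. NH4Cl
Reagents that add atoms: none
Why: SmI2/HMPA reduces the primary C3–I bond by two single-electron transfers, faster than it forms a ketyl from the hindered dialkyl ketone, and the resulting alkylsamarium(III) adds to the C4 carbonyl; this is the intramolecular samarium Barbier cyclisation of ω-iodoalkyl ketones. The cyclopentane C1–C2–C3–C4–C5 closes in the 5-exo-trig mode, with the carbonyl oxygen outside the new ring. C4 is the only new stereocentre: Sm(III) bridges the carbonyl oxygen and the C6 MOM oxygen in a six-membered chelate, which holds C=O syn to C6 and the isopropyl group on the C5–H side, so C3 adds to the open face and the hydroxyl ends cis to C6 and to the C1 methyl. The trans ring fusion is not decided here; it is carried in from the C1/C5 configuration of 18 set in steps 5 and 9. The step needs C–I reduction to outrun C=O reduction and must not epimerise C5 or eliminate the MOM ether; the low temperature, the neutral medium and the inertness of the trisubstituted C7=C8 alkene should secure this.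

Step 13
Reactants: 19 the hydroazulenol
Product: 21 the 7β-allylic alcohol with C8=C9, via allylic hydroperoxide 20 (not isolated)
Conditions: O2, hν, tetraphenylporphyrin (cat.), CH2Cl2, −20 °C; PPh3
Reagents that add atoms: oxygen, O=O
Why: Schenck ene reaction: singlet oxygen should bond to C7 from the β face, anti to the 6α-MOM ether, and take hydrogen from C9 on the more crowded side of the alkene (cis effect; the C6–H geminal to oxygen is not abstracted), moving the double bond to C8=C9 before PPh3 reduces the hydroperoxide with retention.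

Step 14
Reactants: 21 the 7β-allylic alcohol
Product: 22 the 7β-TBS ether
Conditions: TBSOTf, 2,6-lutidine, CH2Cl2, −78 °C
Reagents that add atoms: tert-butyldimethylsilyl triflate, CC(C)(C)[Si](C)(C)OS(=O)(=O)C(F)(F)F
Why: Silyl ether formation at the secondary allylic C7–OH at low temperature; the tertiary C4–OH is too hindered to react.

Step 15
Reactants: 22 the 7β-TBS ether
Product: 23 the 6α-alcohol
Conditions: MgBr2·OEt2, n-BuSH, Et2O, rt
Reagents that add atoms: none
Why: Lewis acid–thiol cleavage of the MOM acetal under conditions that should spare the TBS ether, the alkene and the tertiary alcohol.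

Step 16
Reactants: 23 the 6α-alcohol
Product: 24 the 8α,9α-epoxide
Conditions: VO(acac)2 (cat.), t-BuOOH, CH2Cl2, 0 °C → rt
Reagents that add atoms: tert-butyl hydroperoxide, CC(C)(C)OO
Why: Vanadium-catalysed hydroxyl-directed epoxidation: the homoallylic 6α-hydroxyl binds vanadium and delivers oxygen to the α face of C8=C9, the face also left open by the 7β-silyl ether and the β C1 methyl, which sets C8 and C9.

Step 17
Reactants: 25 4-hydroxybenzoic acid
Product: 27 4-(tert-butyldimethylsilyloxy)benzoic acid, via bis-silyl derivative 26 (not isolated)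
Conditions: TBSCl, imidazole, DMF, rt; K2CO3, MeOH/THF/H2O, rt; aq. HCl to pH 4
Reagents that add atoms: tert-butyldimethylsilyl chloride, CC(C)(C)[Si](C)(C)Cl
Why: Silylation of both acidic hydroxyls followed by selective hydrolysis of the labile silyl ester gives the phenol-protected acid.

Step 18
Reactants: 24 the epoxy diol; 27 4-(tert-butyldimethylsilyloxy)benzoic acid
Product: 29 the bis-silylated 6α-ester, via mixed anhydride 28 (not isolated)
Conditions: 2,4,6-trichlorobenzoyl chloride, Et3N, toluene, rt; 24, DMAP, rt → 40 °C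
Reagents that add atoms: none
Why: Yamaguchi esterification through the mixed anhydride acylates the hindered secondary C6–OH with retention; the tertiary C4–OH and the epoxide should not react.

Step 19
Reactants: 29 the bis-silylated ester
Product: 30 the target CNP0290052.1
Conditions: HF·pyridine, pyridine, THF, 0 °C → rt
Reagents that add atoms: none
Why: Fluoride cleavage of the alkyl and aryl silyl ethers under pyridine-buffered conditions, chosen to avoid acyl migration to O7, Payne rearrangement and acid opening of the trisubstituted epoxide.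

**Compound list**
1 | 3-methylcyclohex-2-en-1-one | CC1=CC(=O)CCC1 | starting material
2 | 3,6-dimethylcyclohex-2-en-1-one (racemic) | CC1=CC(=O)C(C)CC1 | intermediate
3 | 1,4-dimethyl-2-(trimethylsilyloxy)cyclohexa-1,3-diene | CC1=CC(O[Si](C)(C)C)=C(C)CC1 | intermediate
4 | 3,6-dimethyl-1-(trimethylsilyloxy)bicyclo[4.1.0]hept-2-ene (racemic, cis-fused cyclopropane) | CC1=CC2(O[Si](C)(C)C)CC2(C)CC1 | intermediate
5 | 6-chloro-3,6-dimethylcyclohept-2-en-1-one (racemic) | CC1=CC(=O)CC(C)(Cl)CC1 | intermediate
6 | 3,6-dimethylcyclohepta-2,6-dien-1-one | CC1=CC(=O)C=C(C)CC1 | intermediate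
7 | vinylmagnesium bromide | C=C[Mg]Br | starting material
8 | (R)-3,6-dimethyl-6-vinylcyclohept-2-en-1-one (C6 ketone, C7=C8, C1 methyl β, vinyl α) | O=C1C=C(C)CC[C@@](C)(C=C)C1 | intermediate
9 | isobutyraldehyde | CC(C)C=O | starting material
10 | aldol adduct: 8 with a 1-hydroxy-2-methylpropyl group on C5 (lithium alkoxide in the flask; both new centres unassigned) | CC(C)C(O)C1C(=O)C=C(C)CC[C@@]1(C)C=C | intermediate
11 | methanesulfonate of 10 | CC(C)C(OS(C)(=O)=O)C1C(=O)C=C(C)CC[C@@]1(C)C=C | intermediate
12 | (Z)-3,6-dimethyl-7-(2-methylpropylidene)-6-vinylcyclohept-2-en-1-one; C1 methyl β, vinyl α; isopropyl syn to the carbonyl | CC(C)/C=C1\C(=O)C=C(C)CC[C@@]1(C)C=C | intermediate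
13 | 6α (S) alcohol of 12: Z-isobutylidene at C5, C7=C8(CH3), 1β-CH3, 1α-vinyl | CC(C)/C=C1\[C@@H](O)C=C(C)CC[C@@]1(C)C=C | intermediate
14 | 6α-methoxymethyl ether of 13 | CC(C)/C=C1\[C@@H](OCOC)C=C(C)CC[C@@]1(C)C=C | intermediate
15 | trans-fused B-thexyl borinane (ring B–C3–C2–C1–C5–C4; 5α-H; 6α-OMOM; C7=C8) | CC(C)[C@@H]1B(C(C)(C)C(C)C)CC[C@]2(C)CCC(C)=C[C@H](OCOC)[C@H]21 | intermediate
16 | diol: 1β,8-dimethylcyclohept-7-ene with 1α-(2-hydroxyethyl), 5β-[(S)-1-hydroxy-2-methylpropyl] (5α-H), 6α-OMOM | CC(C)[C@H](O)[C@@H]1[C@@H](OCOC)C=C(C)CC[C@@]1(C)CCO | intermediate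
17 | iodo alcohol: as 16 with 1α-(2-iodoethyl) | CC(C)[C@H](O)[C@@H]1[C@@H](OCOC)C=C(C)CC[C@@]1(C)CCI | intermediate
18 | iodo ketone (key-step precursor): 1β,8-dimethylcyclohept-7-ene with 1α-(2-iodoethyl), 5β-isobutyryl (5α-H), 6α-OMOM | CC(C)C(=O)[C@@H]1[C@@H](OCOC)C=C(C)CC[C@@]1(C)CCI | intermediate
19 | trans-fused hydroazulenol (key-step product): 4β-OH, 4α-isopropyl, 5α-H, 6α-OMOM, 1β-CH3, C7=C8 with 8-CH3 | CC(C)[C@]1(O)CC[C@]2(C)CCC(C)=C[C@H](OCOC)[C@H]21 | intermediate
20 | 7β-hydroperoxide with C8=C9, otherwise as 19 | CC(C)[C@]1(O)CC[C@]2(C)CC=C(C)[C@@H](OO)[C@H](OCOC)[C@H]21 | intermediate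
21 | 7β-alcohol with C8=C9 (4β-OH, 6α-OMOM) | CC(C)[C@]1(O)CC[C@]2(C)CC=C(C)[C@@H](O)[C@H](OCOC)[C@H]21 | intermediate
22 | 7β-tert-butyldimethylsilyl ether of 21 | CC(C)[C@]1(O)CC[C@]2(C)CC=C(C)[C@@H](O[Si](C)(C)C(C)(C)C)[C@H](OCOC)[C@H]21 | intermediate
23 | 4β,6α-diol with 7β-OTBS and C8=C9 | CC(C)[C@]1(O)CC[C@]2(C)CC=C(C)[C@@H](O[Si](C)(C)C(C)(C)C)[C@H](O)[C@H]21 | intermediate
24 | 8α,9α-epoxide of 23 (8β-CH3) | CC(C)[C@]1(O)CC[C@]2(C)C[C@@H]3O[C@]3(C)[C@@H](O[Si](C)(C)C(C)(C)C)[C@H](O)[C@H]21 | intermediate
25 | 4-hydroxybenzoic acid | OC(=O)c1ccc(O)cc1 | starting material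
26 | tert-butyldimethylsilyl 4-(tert-butyldimethylsilyloxy)benzoate | CC(C)(C)[Si](C)(C)OC(=O)c1ccc(O[Si](C)(C)C(C)(C)C)cc1 | intermediate
27 | 4-(tert-butyldimethylsilyloxy)benzoic acid | CC(C)(C)[Si](C)(C)Oc1ccc(cc1)C(O)=O | intermediate
28 | 4-(tert-butyldimethylsilyloxy)benzoic 2,4,6-trichlorobenzoic anhydride | CC(C)(C)[Si](C)(C)Oc1ccc(cc1)C(=O)OC(=O)c1c(Cl)cc(Cl)cc1Cl | intermediate
29 | 6α-[4-(tert-butyldimethylsilyloxy)benzoate] of 24 (7β-OTBS, 8α,9α-epoxide, 4β-OH) | CC(C)[C@]1(O)CC[C@]2(C)C[C@@H]3O[C@]3(C)[C@@H](O[Si](C)(C)C(C)(C)C)[C@H](OC(=O)c3ccc(O[Si](C)(C)C(C)(C)C)cc3)[C@H]21 | intermediate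
30 | CNP0290052.1: 8α,9α-epoxy-4β,7β-dihydroxy-4α-isopropyl-1β,8β-dimethyl-trans-hydroazulen-6α-yl 4-hydroxybenzoate (5α-H) | CC(C)[C@]1(O)CC[C@]2(C)C[C@@H]3O[C@]3(C)[C@@H](O)[C@H](OC(=O)c3ccc(O)cc3)[C@H]21 | target

**Step count and risks**
Total: 19 steps. Longest linear sequence: 18 steps (steps 1–16, 18 and 19, from 3-methylcyclohex-2-en-1-one).

Steps most likely to fail:

Step 5. Transfer of an unsubstituted vinyl group to the cross-conjugated, β-disubstituted dienone may be slow or poorly face-selective, so conversion or enantiomeric purity could fall short. The fallback sets out from 6: NHC–copper-catalysed conjugate addition of the (1-trimethylsilylvinyl)aluminium reagent made from trimethylsilylacetylene and DIBAL-H should give the silylvinyl ketone F1, and protodesilylation (CF3CO2H, CH2Cl2) removes silicon and comes back to the route at 8.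

Step 7. With an alkenyl group on both sides of the carbonyl, the catalyst may tell the two flanks apart poorly, which would give a mixture of C6 epimers. The fallback sets out from 12: unselective Luche reduction (NaBH4, CeCl3, MeOH) gives 13 together with its 6β-epimer F2; the two are separated by chromatography, F2 is re-oxidised (MnO2, CH2Cl2) to 12 and recycled, and the route is rejoined at 13.

Step 13. Hydrogen abstraction from the C8 methyl instead of C9, or oxygen delivery to the α face, would erode regio- and facial selectivity. The fallback sets out from 19: epoxidation of C7=C8 on the β face (mCPBA, NaHCO3) gives the 7β,8β-epoxide F3; Meinwald rearrangement with 1,2-hydride shift (BF3·OEt2, −78 °C) gives the C7 ketone F4; dehydrogenation (IBX, DMSO, 70 °C) gives the 8-methyl-Δ8 enone F5; and CBS reduction of the C7 carbonyl, with the catalyst antipode that gives the 7β-alcohol, comes back to the route at 21.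

**Further compounds**
F1 | step 5 | (R)-3,6-dimethyl-6-[1-(trimethylsilyl)vinyl]cyclohept-2-en-1-one | O=C1C=C(C)CC[C@@](C)(C(=C)[Si](C)(C)C)C1
F2 | step 7 | 6β-epimer of 13 | CC(C)/C=C1\[C@H](O)C=C(C)CC[C@@]1(C)C=C
F3 | step 13 | 7β,8β-epoxide of 19 | CC(C)[C@]1(O)CC[C@]2(C)CC[C@@]3(C)O[C@H]3[C@H](OCOC)[C@H]21
F4 | step 13 | C7 ketone with saturated C8 (C8 epimers), 4β-OH, 6α-OMOM | CC(C)[C@]1(O)CC[C@]2(C)CCC(C)C(=O)[C@H](OCOC)[C@H]21
F5 | step 13 | C7 ketone with C8=C9 (8-methyl enone), 4β-OH, 6α-OMOM | CC(C)[C@]1(O)CC[C@]2(C)CC=C(C)C(=O)[C@H](OCOC)[C@H]21
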